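The rate constants come from no measurement.

The product is short chains of L, and I reckon the length of a chain as a contest over each living end D: will its next partner be Q or E? The average counts every chain begun, living or dead.

Q 19 mM; E 5.70 mM; X 1.8 mM; time 25 min

    2 D → D2 (k1 = 12 L mol⁻¹ s⁻¹)
    Q + D → L + D, rate k2*[D]*[Q] (k2 = 8.6 L mol⁻¹ s⁻¹)
    Q + G → D + L (k3 = 97 L mol⁻¹ s⁻¹)
    X → G (k4 = 0.039 s⁻¹)
    D + E → D.E (k5 = 11 L mol⁻¹ s⁻¹)

- a doubled species enters its step squared and goes two at a time
- the average divides the monomer in chains by the number of chains begun, living and dead together
- run time (flask): 25 min

1. average number of monomer units in a chain (chains begun, living or dead) at 25 min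
2. part of the Q that has reacted at 25 min

How many chains are begun? X turns into G with a half-life of 0.30 min, far shorter than the run. Q takes G with a pseudo-first-order constant k·cQ = 1.84 s⁻¹, much larger than the constant 0.039 s⁻¹ with which X decays. So I count one chain of one unit per X, which makes 1.8 mM of chains.

How far does a chain grow? At the charge, an end adds Q at k·cQ = 0.163 s⁻¹ and is captured by E at k·cE = 0.0627 s⁻¹, both pseudo-first-order for the end. Their ratio, the units an end adds on average before E takes it (its kinetic chain length), is 2.61. My reckoning is therefore 3.61 units per chain, and 34.2% of Q reacted.

But that ratio belongs to the first moment; does it drift? Counting 3.61 Q and one E per chain, the fractional loss per mM of chains is 0.190 mM⁻¹ for Q's charge and 0.175 mM⁻¹ for E's, so on this count cQ/cE falls slowly.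

And the pairing of D? Taking cD at its ceiling, the whole charge of X, pairing costs an end 0.0432 s⁻¹, less than capture. I leave it out of the reckoning; pairing shortens an end's life, so I expect my figures to stand somewhat high.

The forecast gives 3.1 units per chain and 30% of Q reacted, both lower than mine, with the ends dying “mainly through E and a little through pairing”.

This flask gives 3.20 units per chain and 30.3% of Q reacted, so the forecast holds. At 25.0 min this flask keeps 70% of its Q and 72% of its E. Put in with these remains, the ratio is 2.51 against 2.61 at the charge. The units per chain beyond the first, 2.20, lie below it.

In the neighbouring flask, with 23 mM of E in place of 5.70 mM and the other charges and the time as before, the same ratio is 0.646, which gives 1.65 units per chain and 15.6% of Q reacted. That flask gives 1.61 and 15.2%.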